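## Analysis of the target

The target is a 2,4-dihydroxybenzoic acid built on a single benzene ring (C1 carboxyl, C2 and C4 hydroxyl). At C6 it carries an unbranched fifteen-carbon chain (C1' at the ring to C15') with a Z-alkene at C8'=C9' and an acetoxy group at C10'. C10' is the only stereocentre, (R), and it is allylic. Nothing else in the molecule can relay or correct it, so it must be brought in enantiopure and its C–O bond must never be ionised; the Z geometry is the only other stereochemical element. The sensitive groups are three:

- the secondary Z-allylic acetate, which is prone to ionisation by Lewis or strong Brønsted acids, to 1,3-acyloxy shift on heating, to π-allyl formation with zerovalent palladium and to acyl cleavage by base;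
- the Z-alkene, which excludes hydrogenolysis, halogen oxidants and radical thiol chemistry;
- the 2,4-dihydroxybenzoic acid, which loses CO2 when heated in acid.

Two things make the synthesis hard. First, the contiguous C6-alkyl / C1-carboxyl / C2-oxygen array cannot be reached by electrophilic substitution or directed metalation of a 5-alkylresorcinol ether, which functionalise the position between the two oxygens. Second, the acetate must end up on the alcohol alone although the two phenols are acylated more easily. The strategy rests on the adjacent pair C6 and C1, with C1 next to the C2 oxygen. This is the pattern left when a carbon nucleophile adds to a 3-oxygenated benzyne at the aryne carbon remote from oxygen and the aryl anion formed ortho to oxygen is trapped by an electrophile; here the chain is the nucleophile and CO2 the electrophile. Because the phenol protecting groups must survive organolithium and Grignard reagents yet come off without Lewis acids or hot nucleophiles, the phenols are carried as methoxymethyl acetals rather than methyl ethers, and C10'–OH as a silyl ether.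

## Retrosynthetic reasoning

**Target 18 to triacetate 17 and triol acid 15.** The two aryl O–acetyl bonds are cut, in the sense of re-adding them. Direct acetylation of C10'–OH in the presence of two free phenols is not selective. All three hydroxyls of 15 are therefore acetylated to 17 (the carboxyl passes through mixed anhydride 16, which water returns to the acid). The forward reaction must then remove only the aryl acetates. Ammonolysis does this, because phenoxides conjugated to the carboxyl are far better leaving groups than the hindered secondary alkoxide at C10'.

**Triol acid 15 to protected acid 14.** The two aryl O–CH2 acetal bonds and the C10' O–Si bond are cut together. One mild acid solvolysis removes all three groups, so the allylic centre never meets a Lewis acid. Methyl ethers at C2–O and C4–O were rejected at this point. Their cleavage needs boron or aluminium halides, which ionise the allylic C10'–O bond, or hot thiolate, which stalls after the first demethylation once a phenoxide is formed. The forward reaction has to proceed near room temperature so that the liberated dihydroxybenzoic acid keeps its carboxyl.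

**Protected acid 14 to fluoroarene 9, Grignard reagent 7 and carbon dioxide 10.** This is the key disconnection: C6–C1' and C1–CO2H are cut at once. These are exactly the two ring bonds on adjacent carbons next to the C2 oxygen, and aryne 12 accounts for both. Cutting here makes the route fully convergent, keeps the ring at the aromatic oxidation level throughout and asks of the chain only that it be a primary alkylmagnesium halide. The forward reaction has to achieve three things:

- lithiation of 9 next to fluorine (giving 11);
- addition of 7 to 12 at the carbon remote from oxygen (giving 13);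
- carboxylation of 13 by 10.

**Fluoroarene 9 to diol 8.** The two O–CH2 bonds are cut; double O-alkylation of the symmetric diol 8 gives 9 in one step. Symmetry matters in the forward direction, because lithiation on either side of fluorine leads to the same aryne 12.

**Grignard reagent 7 to bromide 6 and bromoalkyne 5.** The C1'–Mg bond comes from the C1'–Br bond of 6. The Z-alkene is traced to the alkyne of 5, because syn semi-hydrogenation sets the Z geometry reliably and because an alkyne allows the chain to be assembled by acetylide alkylation. The forward steps must leave the primary bromide and the allylic silyl ether untouched.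

**Bromoalkyne 5 to silyl ether 2 and dibromide 3, and 2 to alcohol 1.** The C7'–C8' bond is cut. Acetylide 4, derived from 2, displaces one bromide of the symmetric C7 dibromide 3, used in excess so that the second bromide remains for the later magnesium insertion. The stereocentre is bought with 1 and only silylated, so no step of the route has to create or control it.

## Alternatives that were turned down

**Alternative 1:** The ring would be built from acyclic carbon. Cutting C1–C6 and C2–C3 leads to E-enone A1, which carries the chain on its β-carbon, and malonate diester A2. In the forward direction a strong alkoxide base would trigger Michael addition of A2 to A1 and then an intramolecular Claisen condensation of the methyl ketone enolate onto one ester, giving cyclohexanedione ester A3, to be aromatised afterwards.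

- For: the reagents are cheap, the chain never has to become an organometallic, and the substitution pattern is fixed by connectivity. On regiochemical certainty it is stronger than the aryne route.
- Against: A3 carries two hydrogens more than the arene. Its dehydrogenation needs halogenation–dehydrohalogenation or metal-salt and quinone oxidants, all of which attack the electron-rich Z-alkene or its allylic positions. The chain must first be elaborated to a C16 aldehyde and then to A1. Ester cleavage at the dione stage invites decarboxylation of a β-keto acid. After aromatisation the free phenols pose the same acetylation problem.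
- Comparison: the chosen route starts from a ring that is already aromatic, so no oxidant meets the alkene, and it needs fewer chain operations. In place of built-in regiochemistry it relies on the directing effects of fluorine and of the C2 oxygen.

**Alternative 2:** Cutting C1–C2 and C5–C6 gives ynoate A4, which carries the finished chain including the acetate, and cyclic bis-silyloxy diene A5. Heating would give a Diels–Alder adduct that ejects its gem-dimethyl bridge as an alkene (Alder–Rickert), leaving resorcylate A6 with free phenols after desilylating work-up.

- For: it is the most convergent plan. The acetate is in place before the ring exists and the phenols are never protected, so the end-game shrinks to one ester cleavage. On protecting-group economy it is clearly stronger.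
- Against: a β-alkyl ynoate is a weak dienophile, and the cycloaddition and cycloreversion usually need long heating well above 150 °C. Under such conditions the secondary Z-allylic acetate can undergo 1,3-acyloxy shift, which moves the oxygen from C10' to C8', and can eliminate to a diene; the Z-alkene can isomerise. The final fluoride-mediated ester cleavage would have to spare an acetate next to two free phenols. A4 also needs its own multistep preparation.
- Comparison: the chosen route forms both ring–carbon bonds between −78 °C and room temperature, where C10' and the alkene are spectators. It pays for this with phenol protection and deprotection.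

**Alternative 3:** Cutting C1–C6 in the aldol sense leads to open-chain triketo ester A9 and, one step further back, to diketo-dioxinone A7. Thermolysis of A7 would release an acyl ketene, alcohol A8 would trap it as A9, and mild carbonate base followed by weak acid would close and dehydrate the ring to resorcylate A10.

- For: it is biomimetic and forms the ring at the correct oxidation level under mild conditions, with unambiguous regiochemistry and no phenol protecting groups. On predictability of the ring-forming event it is at least as strong as the aryne coupling.
- Against: A7 requires two successive C-acylations of dioxinone-derived enolates with a chain acyl donor. The chain must first be turned into a C16 acid derivative and then carried through several highly enolised, chelating polycarbonyl intermediates, which adds roughly three to four linear steps on the stereochemically valuable fragment. A10 still needs ester cleavage, desilylation and acetylation in the presence of free phenols.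
- Comparison: the chosen route is shorter and places its one demanding step on a simple primary bromide. What it gives up is the mildness and regiochemical certainty of the ring closure in A10.

Key step: step 6

Remark: compounds 1, 3, 8 and 10 are taken as purchased materials, 1 as the (R)-enantiomer; chain locants C1'–C15' count from the ring carbon outward and are used in all names.

## Route

Step 1
Reactants: 1 (R)-oct-1-yn-3-ol
Product: 2 (R)-3-(tert-butyldimethylsilyloxy)oct-1-yne
Conditions: TBSCl, imidazole, DMF, 0 °C → rt
Reagents that add atoms: tert-butyldimethylsilyl chloride, CC(C)(C)[Si](C)(C)Cl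
Why: Standard O-silylation of a secondary propargylic alcohol; the C–O bond of the future C10' is not broken, so the (R) configuration bought with 1 is carried over unchanged.

Step 2
Reactants: 2 (R)-3-(tert-butyldimethylsilyloxy)oct-1-yne; 3 1,7-dibromoheptane
Product: 5 (R)-1-bromo-10-(tert-butyldimethylsilyloxy)pentadec-8-yne, via lithium acetylide 4 (not isolated)
Conditions: n-BuLi, THF, −78 °C; then DMPU, 3 (4 equiv), −78 °C → rt
Reagents that add atoms: none
Why: Deprotonation of the terminal alkyne and SN2 alkylation of the lithium acetylide by a primary bromide in a dipolar cosolvent form C7'–C8'; the excess of the symmetric dibromide suppresses double alkylation and the surplus is recovered. The silyl ether masks the alkoxide and the stereocentre is not involved.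

Step 3
Reactants: 5 (R)-1-bromo-10-(tert-butyldimethylsilyloxy)pentadec-8-yne
Product: 6 (8Z,10R)-1-bromo-10-(tert-butyldimethylsilyloxy)pentadec-8-ene
Conditions: H2 (1 atm), Pd/CaCO3 poisoned with Pb(OAc)2, quinoline, hexane–EtOAc, rt
Reagents that add atoms: none
Why: Lindlar semi-hydrogenation: syn delivery of hydrogen on the poisoned palladium surface gives the Z-alkene and quinoline holds back over-reduction; the primary C–Br bond and the silyl ether are inert and the allylic stereocentre is not touched.

Step 4
Reactants: 6 (8Z,10R)-1-bromo-10-(tert-butyldimethylsilyloxy)pentadec-8-ene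
Product: 7 [(8Z,10R)-10-(tert-butyldimethylsilyloxy)pentadec-8-en-1-yl]magnesium bromide
Conditions: Mg turnings, BrCH2CH2Br (cat.), THF, 40 °C; titrated solution used directly
Reagents that add atoms: magnesium, [Mg]
Why: Oxidative insertion of magnesium into the primary C–Br bond gives the Grignard reagent; the Z-alkene and the silyl ether offer no electrophilic or acidic site, and slow addition of 6 keeps Wurtz coupling low.

Step 5
Reactants: 8 5-fluorobenzene-1,3-diol
Product: 9 1-fluoro-3,5-bis(methoxymethoxy)benzene
Conditions: MOMCl, iPr2NEt, CH2Cl2, 0 °C → rt
Reagents that add atoms: chloromethyl methyl ether, COCCl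
Why: Double O-alkylation of the phenols by the reactive α-chloro ether under amine base; the resulting acetals tolerate organolithium and Grignard reagents and are later removable by mild acid.

Step 6
Reactants: 9 1-fluoro-3,5-bis(methoxymethoxy)benzene; 7 [(8Z,10R)-10-(tert-butyldimethylsilyloxy)pentadec-8-en-1-yl]magnesium bromide; 10 carbon dioxide
Product: 14 2,4-bis(methoxymethoxy)-6-[(8Z,10R)-10-(tert-butyldimethylsilyloxy)pentadec-8-en-1-yl]benzoic acid, via aryllithium 11 (not isolated), via aryne 12 (not isolated), via arylmagnesium bromide 13 (not isolated)
Conditions: LiTMP (lithium 2,2,6,6-tetramethylpiperidide, from the amine and n-BuLi), THF, −78 °C; then 7 (1.5 equiv), −78 °C → rt; then CO2 (dry gas), −40 °C → rt; cold aq. citric acid to pH 4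
Reagents that add atoms: none
Why: Lithium 2,2,6,6-tetramethylpiperidide removes the ring proton flanked by fluorine and one acetal oxygen, the most acidic C–H of 9, to give 11; metalation between the two acetal oxygens is less favoured, can revert through the amine and cannot eliminate. On warming, 11 loses fluoride to give aryne 12, the same aryne from either side of fluorine because 9 is symmetric. The primary alkylmagnesium 7 adds to the aryne carbon remote from the flanking oxygen (the former C–F carbon, C6 of the product), since the negative charge then develops at C1, where the adjacent C2–O bond stabilises it inductively and the acetal oxygen chelates magnesium, giving 13. Carbon dioxide 10 then carboxylates the C1–Mg bond, so C6–C1' and C1–CO2H are formed in one flask. The closest known reaction type is the three-component coupling of 3-alkoxybenzynes, generated from ortho-lithiated fluoroarenes, with Grignard reagents and CO2. No ring is closed and no stereocentre is created; C10' and the Z-alkene are spectators, and the silyl ether, the acetals and the alkene are inert to the organometallics below room temperature. The two selectivities needed are the site of lithiation, secured by the acidifying fluorine, and the direction of addition to 12, secured by the C2 oxygen; 7 is used in excess so that 13 does not compete for 12.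

Step 7
Reactants: 14 2,4-bis(methoxymethoxy)-6-[(8Z,10R)-10-(tert-butyldimethylsilyloxy)pentadec-8-en-1-yl]benzoic acid
Product: 15 2,4-dihydroxy-6-[(8Z,10R)-10-hydroxypentadec-8-en-1-yl]benzoic acid
Conditions: aq. HCl (ca. 0.5 M overall), MeOH–THF, rt → 35 °C
Reagents that add atoms: none
Why: Acid-catalysed acetal exchange with the solvent removes both aryl methoxymethyl groups (the one ortho to the carboxyl assisted by the neighbouring acid) and solvolyses the secondary silyl ether in the same operation. Esterification is not expected because the carboxyl is flanked by two ortho substituents, and the unactivated secondary allylic alcohol should not ionise under these mild conditions.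

Step 8
Reactants: 15 2,4-dihydroxy-6-[(8Z,10R)-10-hydroxypentadec-8-en-1-yl]benzoic acid
Product: 17 2,4-diacetoxy-6-[(8Z,10R)-10-acetoxypentadec-8-en-1-yl]benzoic acid, via mixed anhydride 16 (not isolated)
Conditions: Ac2O, pyridine, DMAP (cat.), CH2Cl2, 0 °C → rt; then H2O–THF, rt
Reagents that add atoms: acetic anhydride, CC(=O)OC(C)=O
Why: Exhaustive O-acetylation under nucleophilic catalysis acylates both phenols and the C10' alcohol with retention, since the C10'–O bond is not broken. The carboxyl is converted into the mixed anhydride 16, which water cleaves at the unhindered acetyl carbonyl to return the free acid.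

Step 9
Reactants: 17 2,4-diacetoxy-6-[(8Z,10R)-10-acetoxypentadec-8-en-1-yl]benzoic acid
Product: 18 2,4-dihydroxy-6-[(8Z,10R)-10-acetoxypentadec-8-en-1-yl]benzoic acid
Conditions: NH3 (7 M in MeOH), THF, 0 °C, close monitoring; then cold aq. citric acid
Reagents that add atoms: none
Why: Chemoselective ammonolysis: the aryl acetates, whose phenoxide leaving groups are stabilised by the ortho and para carboxyl, should react with ammonia at 0 °C far faster than the hindered secondary alkyl acetate, so short exposure leaves the C10' ester in place. The carboxyl is masked as its ammonium salt and is regenerated on acidification.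

## Compound list

1 | (R)-oct-1-yn-3-ol | CCCCC[C@H](C#C)O | starting material
2 | (R)-3-(tert-butyldimethylsilyloxy)oct-1-yne | CCCCC[C@H](C#C)O[Si](C)(C)C(C)(C)C | intermediate
3 | 1,7-dibromoheptane | BrCCCCCCCBr | starting material
4 | [(R)-3-(tert-butyldimethylsilyloxy)oct-1-yn-1-yl]lithium | CCCCC[C@H](C#C[Li])O[Si](C)(C)C(C)(C)C | intermediate (not isolated)
5 | (R)-1-bromo-10-(tert-butyldimethylsilyloxy)pentadec-8-yne | CCCCC[C@H](C#CCCCCCCCBr)O[Si](C)(C)C(C)(C)C | intermediate
6 | (8Z,10R)-1-bromo-10-(tert-butyldimethylsilyloxy)pentadec-8-ene | CCCCC[C@H](/C=C\CCCCCCCBr)O[Si](C)(C)C(C)(C)C | intermediate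
7 | [(8Z,10R)-10-(tert-butyldimethylsilyloxy)pentadec-8-en-1-yl]magnesium bromide | CCCCC[C@H](/C=C\CCCCCCC[Mg]Br)O[Si](C)(C)C(C)(C)C | intermediate
8 | 5-fluorobenzene-1,3-diol | Oc1cc(O)cc(F)c1 | starting material
9 | 1-fluoro-3,5-bis(methoxymethoxy)benzene | COCOc1cc(F)cc(OCOC)c1 | intermediate
10 | carbon dioxide | O=C=O | starting material
11 | [2-fluoro-4,6-bis(methoxymethoxy)phenyl]lithium | [Li]c1c(F)cc(OCOC)cc1OCOC | intermediate (not isolated)
12 | 3,5-bis(methoxymethoxy)benzyne | COCOC1=CC(OCOC)=CC#C1 | intermediate (not isolated)
13 | {2,4-bis(methoxymethoxy)-6-[(8Z,10R)-10-(tert-butyldimethylsilyloxy)pentadec-8-en-1-yl]phenyl}magnesium bromide | CCCCC[C@H](/C=C\CCCCCCCc1cc(OCOC)cc(OCOC)c1[Mg]Br)O[Si](C)(C)C(C)(C)C | intermediate (not isolated)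
14 | 2,4-bis(methoxymethoxy)-6-[(8Z,10R)-10-(tert-butyldimethylsilyloxy)pentadec-8-en-1-yl]benzoic acid | CCCCC[C@H](/C=C\CCCCCCCc1cc(OCOC)cc(OCOC)c1C(=O)O)O[Si](C)(C)C(C)(C)C | intermediate
15 | 2,4-dihydroxy-6-[(8Z,10R)-10-hydroxypentadec-8-en-1-yl]benzoic acid | CCCCC[C@H](/C=C\CCCCCCCc1cc(O)cc(O)c1C(=O)O)O | intermediate
16 | acetic 2,4-diacetoxy-6-[(8Z,10R)-10-acetoxypentadec-8-en-1-yl]benzoic anhydride | CCCCC[C@H](/C=C\CCCCCCCc1cc(OC(C)=O)cc(OC(C)=O)c1C(=O)OC(C)=O)OC(C)=O | intermediate (not isolated)
17 | 2,4-diacetoxy-6-[(8Z,10R)-10-acetoxypentadec-8-en-1-yl]benzoic acid | CCCCC[C@H](/C=C\CCCCCCCc1cc(OC(C)=O)cc(OC(C)=O)c1C(=O)O)OC(C)=O | intermediate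
18 | 2,4-dihydroxy-6-[(8Z,10R)-10-acetoxypentadec-8-en-1-yl]benzoic acid | CCCCC[C@H](/C=C\CCCCCCCc1cc(O)cc(O)c1C(=O)O)OC(C)=O | target

## Step count and least certain steps

Total step count: 9.
Longest linear sequence: 8 steps (1 → 2 → 5 → 6 → 7 → 14 → 15 → 17 → 18, steps 1–4 and 6–9); step 5 is a one-step branch to 9.

**Step 6 (key step).** Several processes can erode it:

- competing metalation of 9 between the two acetal oxygens;
- capture of aryne 12 by the product organometallic 13 or by the liberated amine instead of by 7;
- protonation of 13 by the amine before carboxylation;
- loss of the surplus of the valuable reagent 7 as its carboxylation product.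

The fallback sets out from 7, comes back at 14 and replaces the aryne by a cross-coupling on a ring that already carries the carboxyl carbon. Commercial methyl 2,4,6-trihydroxybenzoate F1 would be bis-protected (MOMCl, iPr2NEt, CH2Cl2; the hydroxyl hydrogen-bonded to the ester stays free) to methyl 2-hydroxy-4,6-bis(methoxymethoxy)benzoate F2. This would be converted with Tf2O and pyridine into the aryl triflate methyl 2,4-bis(methoxymethoxy)-6-(trifluoromethylsulfonyloxy)benzoate F3. Reagent 7 would be transmetalated with ZnBr2 to the alkylzinc bromide F4 and joined to F3 by Negishi coupling under Pd(dppf)Cl2 catalysis to give the methyl ester F5. Hydrolysis of this hindered ester (KOH, DMSO–H2O, 80 °C) would give 14.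

**Step 9.** The risk is over-reaction, that is ammonolysis of the C10' acetate once the aryl acetates are gone, or incomplete cleavage of the acetate at C4. The fallback sets out from 14 and comes back at 18; it installs the acetate before the phenols are unmasked, so no selective deacylation is needed. Bu4NF in THF would remove the silyl ether to give 2,4-bis(methoxymethoxy)-6-[(8Z,10R)-10-hydroxypentadec-8-en-1-yl]benzoic acid F6. Ac2O, pyridine and DMAP, with aqueous work-up to return the free carboxyl, would give the mono-acetate F7. ZnBr2 with n-PrSH in CH2Cl2 at 0 °C, a Lewis-acid-mediated transfer of the acetal carbon to the thiol that is complete within minutes and leaves alkyl acetates intact, would then release both phenols and give 18.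

**Step 7.** The risks are loss of CO2 from the liberated dihydroxybenzoic acid if warming is needed for the acetal para to the carboxyl, and acid-promoted ionisation with allylic transposition at the free C10' carbinol. The fallback sets out from 14 and comes back at 15; it separates the two deprotections so that no protic acid meets the free allylic alcohol. ZnBr2 with n-PrSH (CH2Cl2, 0 °C) would cleave the acetals while the silyl ether stays in place, giving 2,4-dihydroxy-6-[(8Z,10R)-10-(tert-butyldimethylsilyloxy)pentadec-8-en-1-yl]benzoic acid F8. Bu4NF in THF would then give 15.

**Step 2.** The risks are double alkylation of the symmetric dibromide, sluggish substitution by the inductively deactivated acetylide and tedious separation from excess 3. The fallback sets out from 2 and comes back at 14; it uses a dihalide with two leaving groups of different reactivity instead of a statistical excess. Acetylide 4 would be alkylated with 1-bromo-7-chloroheptane F9 at the bromide only, giving the chloroalkyne F10. The same semi-hydrogenation would give the Z-chloroalkene F11. Magnesium in refluxing THF would give the alkylmagnesium chloride F12, which takes the place of 7 in step 6 and delivers 14.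

## Further compounds

F1 | step 6 | methyl 2,4,6-trihydroxybenzoate | COC(=O)c1c(O)cc(O)cc1O
F2 | step 6 | methyl 2-hydroxy-4,6-bis(methoxymethoxy)benzoate | COCOc1cc(O)c(C(=O)OC)c(OCOC)c1
F3 | step 6 | methyl 2,4-bis(methoxymethoxy)-6-(trifluoromethylsulfonyloxy)benzoate | COCOc1cc(OS(=O)(=O)C(F)(F)F)c(C(=O)OC)c(OCOC)c1
F4 | step 6 | [(8Z,10R)-10-(tert-butyldimethylsilyloxy)pentadec-8-en-1-yl]zinc bromide | CCCCC[C@H](/C=C\CCCCCCC[Zn]Br)O[Si](C)(C)C(C)(C)C
F5 | step 6 | methyl 2,4-bis(methoxymethoxy)-6-[(8Z,10R)-10-(tert-butyldimethylsilyloxy)pentadec-8-en-1-yl]benzoate | CCCCC[C@H](/C=C\CCCCCCCc1cc(OCOC)cc(OCOC)c1C(=O)OC)O[Si](C)(C)C(C)(C)C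
F6 | step 9 | 2,4-bis(methoxymethoxy)-6-[(8Z,10R)-10-hydroxypentadec-8-en-1-yl]benzoic acid | CCCCC[C@H](/C=C\CCCCCCCc1cc(OCOC)cc(OCOC)c1C(=O)O)O
F7 | step 9 | 2,4-bis(methoxymethoxy)-6-[(8Z,10R)-10-acetoxypentadec-8-en-1-yl]benzoic acid | CCCCC[C@H](/C=C\CCCCCCCc1cc(OCOC)cc(OCOC)c1C(=O)O)OC(C)=O
F8 | step 7 | 2,4-dihydroxy-6-[(8Z,10R)-10-(tert-butyldimethylsilyloxy)pentadec-8-en-1-yl]benzoic acid | CCCCC[C@H](/C=C\CCCCCCCc1cc(O)cc(O)c1C(=O)O)O[Si](C)(C)C(C)(C)C
F9 | step 2 | 1-bromo-7-chloroheptane | ClCCCCCCCBr
F10 | step 2 | (R)-10-(tert-butyldimethylsilyloxy)-1-chloropentadec-8-yne | CCCCC[C@H](C#CCCCCCCCCl)O[Si](C)(C)C(C)(C)C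
F11 | step 2 | (8Z,10R)-10-(tert-butyldimethylsilyloxy)-1-chloropentadec-8-ene | CCCCC[C@H](/C=C\CCCCCCCCl)O[Si](C)(C)C(C)(C)C
F12 | step 2 | [(8Z,10R)-10-(tert-butyldimethylsilyloxy)pentadec-8-en-1-yl]magnesium chloride | CCCCC[C@H](/C=C\CCCCCCC[Mg]Cl)O[Si](C)(C)C(C)(C)C
A1 | alternative 1 | (3E,12Z,14R)-14-(tert-butyldimethylsilyloxy)nonadeca-3,12-dien-2-one | CCCCC[C@H](/C=C\CCCCCCC/C=C/C(C)=O)O[Si](C)(C)C(C)(C)C
A2 | alternative 1 | bis[2-(trimethylsilyl)ethyl] malonate | C[Si](C)(C)CCOC(=O)CC(=O)OCC[Si](C)(C)C
A3 | alternative 1 | 2-(trimethylsilyl)ethyl 6-[(8Z,10R)-10-(tert-butyldimethylsilyloxy)pentadec-8-en-1-yl]-2,4-dioxocyclohexane-1-carboxylate (ring centres unassigned) | CCCCC[C@H](/C=C\CCCCCCCC1CC(=O)CC(=O)C1C(=O)OCC[Si](C)(C)C)O[Si](C)(C)C(C)(C)C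
A4 | alternative 2 | 2-(trimethylsilyl)ethyl (11Z,13R)-13-acetoxyoctadec-11-en-2-ynoate | CCCCC[C@H](/C=C\CCCCCCCC#CC(=O)OCC[Si](C)(C)C)OC(C)=O
A5 | alternative 2 | 5,5-dimethyl-1,3-bis(trimethylsilyloxy)cyclohexa-1,3-diene | C[Si](C)(C)OC1=CC(=CC(C)(C)C1)O[Si](C)(C)C
A6 | alternative 2 | 2-(trimethylsilyl)ethyl 2,4-dihydroxy-6-[(8Z,10R)-10-acetoxypentadec-8-en-1-yl]benzoate | CCCCC[C@H](/C=C\CCCCCCCc1cc(O)cc(O)c1C(=O)OCC[Si](C)(C)C)OC(C)=O
A7 | alternative 3 | 6-[(12Z,14R)-14-(tert-butyldimethylsilyloxy)-2,4-dioxononadec-12-en-1-yl]-2,2-dimethyl-4H-1,3-dioxin-4-one | CCCCC[C@H](/C=C\CCCCCCCC(=O)CC(=O)CC1=CC(=O)OC(C)(C)O1)O[Si](C)(C)C(C)(C)C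
A8 | alternative 3 | 2-(trimethylsilyl)ethanol | C[Si](C)(C)CCO
A9 | alternative 3 | 2-(trimethylsilyl)ethyl (15Z,17R)-17-(tert-butyldimethylsilyloxy)-3,5,7-trioxodocos-15-enoate | CCCCC[C@H](/C=C\CCCCCCCC(=O)CC(=O)CC(=O)CC(=O)OCC[Si](C)(C)C)O[Si](C)(C)C(C)(C)C
A10 | alternative 3 | 2-(trimethylsilyl)ethyl 2,4-dihydroxy-6-[(8Z,10R)-10-(tert-butyldimethylsilyloxy)pentadec-8-en-1-yl]benzoate | CCCCC[C@H](/C=C\CCCCCCCc1cc(O)cc(O)c1C(=O)OCC[Si](C)(C)C)O[Si](C)(C)C(C)(C)C
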